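## The problem

Target 14 is a single γ-butyrolactone (ring C: O1, carbonyl C2, C3, C4, C5) with two different benzyl arms. C3 carries the benzylic carbon C7 and ring A (4-hydroxy-3-methoxyphenyl); C4 carries the benzylic carbon C7' and ring B (3-hydroxy-4-methoxyphenyl); the arms are trans, (3R,4R). Rings A and B differ only in which oxygen is methylated, so the chain C7–C3–C4–C7' cannot come from dimerising one phenylpropanoid. The two halves must enter as separate, already differentiated building blocks and be joined unsymmetrically, with C2 and C5 at different oxidation levels. C4 has no acidifying neighbour and must be set under absolute control, whereas C3 is α to the lactone carbonyl, can be equilibrated and prefers to lie trans to the C4 arm; C4 can therefore control C3, but not the reverse. The two phenols are easily oxidised to quinone methides and would quench carbene, enolate and hydride reagents, so they stay masked to the end, and the lactone does not tolerate hydroxide or alkoxide for long. The enabling feature is electronic: ring B has its methoxy group para to C7', so C7' is a donor-substituted carbon, and C3 lies between the lactone carbonyl C2 and C7, so with C7 at the ketone level C3 is doubly acceptor-substituted. A C3–C7' bond would then be the push–pull bond of a donor–acceptor cyclopropane, which carbene addition to a cinnamyl alkene can make and hydrogenolysis can break.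

## Retrosynthesis

14 ⇒ 12. No skeletal bond is cut; the C7 methylene of 14 is traced back to a ketone, giving β-keto lactone 12 (carbinol 13 lies between them in the forward sense). Keeping C7 as CH2 throughout would leave C3 with one acceptor only and would demand a separate C3–C7 bond formation late in the route. The ketone instead makes C3 a β-dicarbonyl methine that finds the trans arrangement by itself and gives the future carbene carbon its second acceptor. The precursor is no smaller, but much richer in usable reactivity. The forward step must take an aryl ketone to CH2 without touching the lactone or the configuration at C3.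

12 ⇒ 11. A bond is added: C3 is joined to C7' and both phenols are benzylated, giving the bicyclic cyclopropane 11. Among possible temporary bonds between the two halves, only C3–C7' links a donor carbon to a doubly activated acceptor carbon inside a three-membered ring. It should therefore cleave under ordinary hydrogenation in preference to C4–C7' (bicycle C5–C6), which has no acceptor. The structure becomes more complex on paper, but two stereochemical problems disappear: the configurations of 11 at C3 and C7' are erased on cleavage, and only C4 has to be right. The forward step asks one reagent to cleave that C–C bond and both benzyl ethers under neutral conditions.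

11 ⇒ 10. Cutting C3–C4 and C3–C7' together returns a carbene carbon C3 and an E alkene C4=C7' held in one ester, the diazo keto ester 10. Against an intermolecular cyclopropanation, the tether fixes the regiochemistry, closes the lactone in the same event and allows only cis fusion. Against cutting C3–C4 alone (conjugate addition to a preformed butenolide), no ring has to be made beforehand and no stoichiometric chiral controller is needed. Precursor 10 is acyclic, achiral and contains every carbon of 14. The forward reaction must select one face of the alkene at C4 and must prefer cyclopropane closure over other carbene pathways.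

10 ⇒ 9. Removing the diazo group leaves β-keto ester 9; the forward reaction is a diazo transfer to an active methylene group under mild amine base, which the cinnamyl ester tolerates.

9 ⇒ 7 + 4. The ester bond O1–C2 is cut. A crossed Claisen condensation (cutting C3–C7) would need a preformed ester enolate; acyl Meldrum's acid 7 instead releases aroylketene 8 on heating, which allylic alcohol 4 captures without base or coupling reagent. The two halves are of equal size, so the route is convergent. The forward step asks only that the electron-rich alcohol 4 survive a short period of heating with an acidic enol.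

7 ⇒ 5 + 6 and 4 ⇒ 3 ⇒ 1 + 2. The C3–C7 bond of 7 comes from C-acylation of Meldrum's acid 6 by acid 5. The C4=C7' alkene of 4 comes from olefination of aldehyde 1 with phosphonate 2, which sets the E geometry, followed by reduction of ester 3. Compounds 1, 2, 5 and 6 are catalogue items; the benzyl ethers already present in 1 and 5 are the only protecting groups, and both leave in step 7.

## Roads not taken

Alternative 1: The cut is C4–C7' and C3–C7 on a preformed, auxiliary-bearing butenolide, (5R)-5-menthyloxyfuran-2(5H)-one A1. In the forward sense the lithium anion of dithioacetal A2 adds to C4 of A1 anti to the menthyloxy group, and the enolate is alkylated at C3 by benzylic bromide A3 anti to the new C4 substituent. This gives the 3,4-trans-4,5-trans adduct A4 in one pot; no ring closes.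
- Merits: two skeletal bonds and both stereocentres come from an inexpensive stoichiometric controller; there is no catalyst to tune; trans is set kinetically; trans-dibenzylbutyrolactones are the classical products of this chemistry.
- Weak points: A4 still carries three things to remove by three different reductions (two C–S bonds with Raney Ni or Ni2B, the C5 acetal by borohydride and relactonisation, and the benzyl ethers). The auxiliary is stoichiometric and A1 needs a diastereomer separation. A sulfur-stabilised aryl carbanion at low temperature is required.
- Comparison: in stereochemical reliability this road is the stronger one, and its longest linear sequence would be no longer than that of the chosen plan. The chosen plan sets against it catalytic induction, an achiral precursor that is a plain ester holding every carbon, no sulfur and no cryogenic carbanion, and an end game in which hydrogen over palladium does all the unmasking.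

Alternative 2: The cut is C2–O1 and C2–C3, with carbon monoxide as C2. In the forward sense alkynol A5 reacts with CO under PdI2 and PBu3, and the lactone closes as the E-benzylidene derivative A6.
- Merits: the ring closure is atom-economical and stereochemically silent, so nothing can erode in it; the E geometry follows from syn addition across the alkyne.
- Weak points: the C4 stereocentre is not made in the key step and must be built beforehand in A5 by its own asymmetric sequence plus an aryl–alkyne coupling. C3 is then set by hydrogenating the exocyclic alkene of A6, where hydrogen arrives on the face away from the C4 arm and leads into the cis series, so a separate base epimerisation is needed. Non-carbonylative cyclisation of the alkynol competes.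
- Comparison: this road avoids a diazo compound and a designed chiral ligand, and its key step has no selectivity question at all; in that respect it is better. Both plans lean on thermodynamic correction at C3, but in the chosen plan this happens spontaneously at a readily enolised β-keto lactone and not in an added strong-base step. The chosen plan also makes the stereocentre, the ring and a skeletal bond in one step.

Alternative 3: The cut is C3–C4, together with a sacrificial C7–C7' bond in a cyclobutane. In the forward sense, visible light with [Ir(dF(CF3)ppy)2(dtbbpy)]PF6 and a chiral oxazaborolidine activated by AlBr3 generates the triplet of Lewis-acid-bound ferulate ester A7, which adds to the isoferulyl silyl ether A8 to give the all-trans cyclobutane A9.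
- Merits: the same temporary-bond logic, high convergence from two cinnamyl-level partners, and C3 and C4 set together, trans, under kinetic control; in this last respect it is better than the chosen plan, which leaves C3 to equilibrium.
- Weak points: A8 is a 1,2-disubstituted, electron-rich styrene that can itself be sensitised (E/Z isomerisation, homodimerisation) or oxidised by the excited iridium complex. Four aryl ether oxygens compete for AlBr3, which can also cleave benzyl ethers. The C7–C7' bond of A9 joins two donor carbons in a four-membered ring, with less strain and no push–pull polarisation, so hydrogen over palladium should not break it; the single-electron or dissolving-metal conditions that might do so also threaten the ester and the aryl ethers. Desilylation and lactonisation still follow.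
- Comparison: the ring-forming step is attractive, but the unmasking step is the unsolved part. In the chosen plan the sacrificial bond is strained and polarised, and it falls to the same reagent that removes the protecting groups.

Key step: step 6

Assumption: [Co(por*)] is the divalent cobalt complex of the D2-symmetric porphyrin dianion 5,15-bis(3,5-di-tert-butylphenyl)-10,20-bis{2,6-bis[(S)-2,2-dimethylcyclopropanecarboxamido]phenyl}porphyrinate or of its (R)-amide antipode. The antipode that attacks the Si face of C4 is the one used; which it is must be read from a first run, and both are accessible.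

## Route

Step 1
Reactants: 1 3-(benzyloxy)-4-methoxybenzaldehyde; 2 triethyl phosphonoacetate
Product: 3 ethyl (E)-3-[3-(benzyloxy)-4-methoxyphenyl]prop-2-enoate
Conditions: NaH, THF, 0 °C to rt
Reagents that add atoms: none
Why: Horner–Wadsworth–Emmons olefination of an aromatic aldehyde with a stabilised phosphonate anion gives the E cinnamate; this geometry later places ring B exo on the cyclopropane.

Step 2
Reactants: 3 ethyl (E)-3-[3-(benzyloxy)-4-methoxyphenyl]prop-2-enoate
Product: 4 (E)-3-[3-(benzyloxy)-4-methoxyphenyl]prop-2-en-1-ol
Conditions: i-Bu2AlH (2.2 equiv), CH2Cl2, −78 to 0 °C; aq. potassium sodium tartrate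
Reagents that add atoms: none
Why: Aluminium hydride 1,2-reduction of an α,β-unsaturated ester to the allylic alcohol; the aryl ethers and the alkene geometry are untouched.

Step 3
Reactants: 5 4-(benzyloxy)-3-methoxybenzoic acid; 6 Meldrum's acid (2,2-dimethyl-1,3-dioxane-4,6-dione)
Product: 7 5-{[4-(benzyloxy)-3-methoxyphenyl](hydroxy)methylidene}-2,2-dimethyl-1,3-dioxane-4,6-dione
Conditions: DCC, DMAP, CH2Cl2, 0 °C to rt
Reagents that add atoms: none
Why: Carbodiimide activation of the acid and DMAP-mediated C-acylation of Meldrum's acid (Oikawa–Yonemitsu acylation); the product is a stabilised enol freed from DMAP by an acid wash.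

Step 4
Reactants: 7 5-{[4-(benzyloxy)-3-methoxyphenyl](hydroxy)methylidene}-2,2-dimethyl-1,3-dioxane-4,6-dione; 4 (E)-3-[3-(benzyloxy)-4-methoxyphenyl]prop-2-en-1-ol
Product: 9 (E)-3-[3-(benzyloxy)-4-methoxyphenyl]prop-2-en-1-yl 3-[4-(benzyloxy)-3-methoxyphenyl]-3-oxopropanoate, via aroylketene 8 (not isolated)
Conditions: toluene, 90 °C
Reagents that add atoms: none
Why: Thermal retro-[4+2] fragmentation of the acyl Meldrum's acid releases acetone, CO2 and acylketene 8, which the primary alcohol captures; this is the standard Meldrum's acid route to β-keto esters and needs no added base or coupling reagent.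

Step 5
Reactants: 9 (E)-3-[3-(benzyloxy)-4-methoxyphenyl]prop-2-en-1-yl 3-[4-(benzyloxy)-3-methoxyphenyl]-3-oxopropanoate
Product: 10 (E)-3-[3-(benzyloxy)-4-methoxyphenyl]prop-2-en-1-yl 3-[4-(benzyloxy)-3-methoxyphenyl]-2-diazo-3-oxopropanoate
Conditions: p-ABSA, Et3N, MeCN, 0 °C to rt
Reagents that add atoms: 4-acetamidobenzenesulfonyl azide (p-ABSA), CC(=O)Nc1ccc(cc1)S(=O)(=O)N=[N+]=[N-]
Why: Regitz diazo transfer to the active methylene group of a β-keto ester; the acceptor–acceptor diazo compound formed should be stable to handling and chromatography.

Step 6
Reactants: 10 (E)-3-[3-(benzyloxy)-4-methoxyphenyl]prop-2-en-1-yl 3-[4-(benzyloxy)-3-methoxyphenyl]-2-diazo-3-oxopropanoate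
Product: 11 (1S,5R,6S)-1-[4-(benzyloxy)-3-methoxybenzoyl]-6-[3-(benzyloxy)-4-methoxyphenyl]-3-oxabicyclo[3.1.0]hexan-2-one (ring B exo, cis to the aroyl group)
Conditions: [Co(por*)] (2–5 mol %), toluene, 25–40 °C, N2 atmosphere
Reagents that add atoms: none
Why: The divalent cobalt centre of [Co(por*)], a metal-centred radical, takes up 10, expels N2 and gives a cobalt-bound carbon radical at C3 (a trivalent cobalt carbene radical) held in the chiral pocket by N–H···O=C hydrogen bonds from the amide arms to its carbonyl groups. This radical adds to alkene carbon C4 in a 5-exo-trig closure that forms C3–C4 and the lactone ring and leaves a benzylic radical on C7', stabilised by the para-methoxy group of ring B. A 3-exo-tet radical substitution at C3 then forms C3–C7', closes the cyclopropane and returns divalent cobalt. The closest known reaction type is the asymmetric intramolecular cyclopropanation of allyl α-acceptor-substituted diazoacetates by cobalt amidoporphyrins, with copper bis(oxazoline) carbenoid cyclisation as its closed-shell relative. C4 (C5 of the bicycle, R) is set in the first bond formation by the alkene face the pocket exposes, here the Si face of C4; C3 (C1, S) follows because the three-membered ring can only close cis to the lactone; C7' (C6, S) carries ring B exo because the E geometry of 10 is kept when closure outruns bond rotation. The step therefore needs only enantiofacial selection at C4, since C3 and C7' lose their configuration in step 7. The substrate helps chemoselectivity by having no β-hydrogen on the carbene carbon and a tether that makes the 5-exo addition faster than dimerisation or hydrogen abstraction.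

Step 7
Reactants: 11 (1S,5R,6S)-1-[4-(benzyloxy)-3-methoxybenzoyl]-6-[3-(benzyloxy)-4-methoxyphenyl]-3-oxabicyclo[3.1.0]hexan-2-one
Product: 12 (3S,4R)-3-(4-hydroxy-3-methoxybenzoyl)-4-(3-hydroxy-4-methoxybenzyl)dihydrofuran-2(3H)-one (3,4-trans)
Conditions: H2 (1 atm), 10% Pd/C, EtOAc–EtOH, rt
Reagents that add atoms: none
Why: Heterogeneous hydrogenolysis removes both benzyl ethers and cleaves the cyclopropane bond C1–C6 of the bicycle (C3–C7'), the only ring bond that is benzylic to the donor ring B and also flanked by two carbonyl groups; C4 is untouched. The freed C3 is a β-keto lactone methine that equilibrates by enolisation to the trans isomer; its S descriptor reflects the ketone's priority, not a different spatial arrangement from 14.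

Step 8
Reactants: 12 (3S,4R)-3-(4-hydroxy-3-methoxybenzoyl)-4-(3-hydroxy-4-methoxybenzyl)dihydrofuran-2(3H)-one
Product: 14 (3R,4R)-3-(4-hydroxy-3-methoxybenzyl)-4-(3-hydroxy-4-methoxybenzyl)dihydrofuran-2(3H)-one, via benzylic alcohol 13 (not isolated)
Conditions: H2 (3 atm), 10% Pd/C, AcOH, HClO4 (cat.), rt
Reagents that add atoms: none
Why: Acid-promoted benzylic hydrogenolysis: the para-hydroxyaryl ketone is hydrogenated to carbinol 13, whose C–O bond is then cleaved through the cation stabilised by the para-hydroxy group, as is done for benzylic carbinols and ketones of lignan lactones. C3 enters as the trans epimer and is no longer readily enolised once the ketone is reduced, so the (3R,4R) lactone should result.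

## Compound list

1 | 3-(benzyloxy)-4-methoxybenzaldehyde | COc1ccc(C=O)cc1OCc1ccccc1 | starting material
2 | triethyl phosphonoacetate | CCOC(=O)CP(=O)(OCC)OCC | starting material
3 | ethyl (E)-3-[3-(benzyloxy)-4-methoxyphenyl]prop-2-enoate | CCOC(=O)/C=C/c1ccc(OC)c(OCc2ccccc2)c1 | intermediate
4 | (E)-3-[3-(benzyloxy)-4-methoxyphenyl]prop-2-en-1-ol | OC/C=C/c1ccc(OC)c(OCc2ccccc2)c1 | intermediate
5 | 4-(benzyloxy)-3-methoxybenzoic acid | COc1cc(C(=O)O)ccc1OCc1ccccc1 | starting material
6 | Meldrum's acid (2,2-dimethyl-1,3-dioxane-4,6-dione) | CC1(C)OC(=O)CC(=O)O1 | starting material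
7 | 5-{[4-(benzyloxy)-3-methoxyphenyl](hydroxy)methylidene}-2,2-dimethyl-1,3-dioxane-4,6-dione | CC1(C)OC(=O)C(=C(O)c2ccc(OCc3ccccc3)c(OC)c2)C(=O)O1 | intermediate
8 | 3-[4-(benzyloxy)-3-methoxyphenyl]-3-oxoprop-1-en-1-one (aroylketene, formed and consumed in step 4) | O=C=CC(=O)c1ccc(OCc2ccccc2)c(OC)c1 | intermediate
9 | (E)-3-[3-(benzyloxy)-4-methoxyphenyl]prop-2-en-1-yl 3-[4-(benzyloxy)-3-methoxyphenyl]-3-oxopropanoate | COc1ccc(/C=C/COC(=O)CC(=O)c2ccc(OCc3ccccc3)c(OC)c2)cc1OCc1ccccc1 | intermediate
10 | (E)-3-[3-(benzyloxy)-4-methoxyphenyl]prop-2-en-1-yl 3-[4-(benzyloxy)-3-methoxyphenyl]-2-diazo-3-oxopropanoate | COc1ccc(/C=C/COC(=O)C(=[N+]=[N-])C(=O)c2ccc(OCc3ccccc3)c(OC)c2)cc1OCc1ccccc1 | intermediate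
11 | (1S,5R,6S)-1-[4-(benzyloxy)-3-methoxybenzoyl]-6-[3-(benzyloxy)-4-methoxyphenyl]-3-oxabicyclo[3.1.0]hexan-2-one | COc1ccc(cc1OCc1ccccc1)[C@@H]3[C@H]2COC(=O)[C@]23C(=O)c1ccc(OCc2ccccc2)c(OC)c1 | intermediate
12 | (3S,4R)-3-(4-hydroxy-3-methoxybenzoyl)-4-(3-hydroxy-4-methoxybenzyl)dihydrofuran-2(3H)-one | COc1ccc(C[C@H]2COC(=O)[C@@H]2C(=O)c2ccc(O)c(OC)c2)cc1O | intermediate
13 | (3S,4R)-3-[hydroxy(4-hydroxy-3-methoxyphenyl)methyl]-4-(3-hydroxy-4-methoxybenzyl)dihydrofuran-2(3H)-one (carbinol configuration not defined; formed and consumed in step 8) | COc1ccc(C[C@H]2COC(=O)[C@@H]2C(O)c2ccc(O)c(OC)c2)cc1O | intermediate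
14 | (3R,4R)-3-(4-hydroxy-3-methoxybenzyl)-4-(3-hydroxy-4-methoxybenzyl)dihydrofuran-2(3H)-one | COc1ccc(C[C@H]2COC(=O)[C@@H]2Cc2ccc(O)c(OC)c2)cc1O | target

## Step count and least certain steps

Total steps: 8. Longest linear sequence: 7 (steps 1, 2, 4, 5, 6, 7, 8); step 3 is the one-step side branch.

Step 6 (key step). The most likely failure is insufficient discrimination between the two faces of the alkene at C4, because the aroyl group is bulkier and more electron-rich than the acceptors for which such catalyst pockets are usually tuned. Sluggish activation of the acceptor–acceptor diazo group could also force a higher temperature, which would lower selectivity further. Closure of the benzylic radical on the ketone oxygen instead of on C3 is a lesser concern, because hydrogenolysis of the resulting benzylic C–O bond in step 7 would lead to the same keto lactone 12.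

The fallback sets out from 4 and returns at 14. It moves the asymmetric step to the acceptor-only diazoacetate and installs the C3 arm afterwards by enolate alkylation.
- Alcohol 4 would be acylated with 2,5-dioxopyrrolidin-1-yl 2-diazoacetate and Et3N to give (E)-3-[3-(benzyloxy)-4-methoxyphenyl]prop-2-en-1-yl 2-diazoacetate F1.
- Intramolecular cyclopropanation of F1 with Rh2(MPPIM)4 (dirhodium tetrakis[methyl 1-(3-phenylpropanoyl)-2-oxoimidazolidine-4-carboxylate], antipode chosen for the 1S,5R series) should give (1S,5R,6R)-6-[3-(benzyloxy)-4-methoxyphenyl]-3-oxabicyclo[3.1.0]hexan-2-one F2.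
- Hydrogenolysis (H2, 10% Pd/C) opens the same benzylic, carbonyl-flanked ring bond and removes the benzyl group, giving (R)-4-(3-hydroxy-4-methoxybenzyl)dihydrofuran-2(3H)-one F3.
- Benzyl bromide and K2CO3 return the phenol to (R)-4-[3-(benzyloxy)-4-methoxybenzyl]dihydrofuran-2(3H)-one F4.
- Deprotonation with LiN(SiMe3)2 at −78 °C and alkylation with 4-(benzyloxy)-3-methoxybenzyl bromide (the same bromide as A3), anti to the C4 arm, gives (3R,4R)-3-[4-(benzyloxy)-3-methoxybenzyl]-4-[3-(benzyloxy)-4-methoxybenzyl]dihydrofuran-2(3H)-one F5.
- Hydrogenolysis of F5 gives 14.

Step 7. The most likely failure is stalling after debenzylation, because the quaternary C3 hinders adsorption of the cyclopropane on the metal; partial reduction of the ketone before the ring has opened would give mixtures. Cleavage of the other benzylic ring bond is less likely but cannot be excluded.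

The fallback sets out from 11 and returns at 12. It replaces surface hydrogenolysis by single-electron ring opening. SmI2 in THF–MeOH at −78 °C forms the ketyl of the aroyl group, and the cyclopropylcarbinyl radical can open only at a bond to C3; it should open toward the benzylic radical on C7'. This gives (3S,4R)-3-[4-(benzyloxy)-3-methoxybenzoyl]-4-[3-(benzyloxy)-4-methoxybenzyl]dihydrofuran-2(3H)-one F6. Debenzylation of F6 (H2, 10% Pd/C, EtOAc) gives 12.

Step 8. The most likely failure is acid-catalysed dehydration of the intermediate carbinol to the conjugated benzylidene lactone. Hydrogen would then be delivered to the face away from the C4 arm and the trans relationship would be lost. Stalling at the carbinol stage is the second possibility.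

The fallback sets out from 12 and returns at 14. It separates the two reductions and replaces surface hydrogenolysis by ionic hydrogenation. NaBH4 in MeOH at −20 °C gives carbinol 13, isolated here. Et3SiH with CF3CO2H in CH2Cl2 at 0 °C then transfers hydride directly to the benzylic cation at C7, without passing through an alkene at C3. If some epimerisation at C3 has nevertheless occurred, a final amine-base equilibration would return the material to the trans series.

Step 4. The most likely failure is ionisation of the electron-rich cinnamyl alcohol 4 by the acidic enol 7 at 90 °C, leading to allylic transposition or ether formation in competition with capture of the ketene.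

The fallback sets out from 7 and returns at 9. It keeps the acid away from the alcohol. Heating 7 in methanol gives methyl 3-[4-(benzyloxy)-3-methoxyphenyl]-3-oxopropanoate F7. DMAP-catalysed transesterification of F7 with 4 in refluxing toluene over 4 Å molecular sieves, with removal of methanol, gives 9.

## Further compounds

F1 | step 6 | (E)-3-[3-(benzyloxy)-4-methoxyphenyl]prop-2-en-1-yl 2-diazoacetate | COc1ccc(/C=C/COC(=O)C=[N+]=[N-])cc1OCc1ccccc1
F2 | step 6 | (1S,5R,6R)-6-[3-(benzyloxy)-4-methoxyphenyl]-3-oxabicyclo[3.1.0]hexan-2-one | COc1ccc(cc1OCc1ccccc1)[C@@H]3[C@H]2COC(=O)[C@H]23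
F3 | step 6 | (R)-4-(3-hydroxy-4-methoxybenzyl)dihydrofuran-2(3H)-one | COc1ccc(C[C@H]2COC(=O)C2)cc1O
F4 | step 6 | (R)-4-[3-(benzyloxy)-4-methoxybenzyl]dihydrofuran-2(3H)-one | COc1ccc(C[C@H]2COC(=O)C2)cc1OCc1ccccc1
F5 | step 6 | (3R,4R)-3-[4-(benzyloxy)-3-methoxybenzyl]-4-[3-(benzyloxy)-4-methoxybenzyl]dihydrofuran-2(3H)-one | COc1ccc(C[C@H]2COC(=O)[C@@H]2Cc2ccc(OCc3ccccc3)c(OC)c2)cc1OCc1ccccc1
F6 | step 7 | (3S,4R)-3-[4-(benzyloxy)-3-methoxybenzoyl]-4-[3-(benzyloxy)-4-methoxybenzyl]dihydrofuran-2(3H)-one | COc1ccc(C[C@H]2COC(=O)[C@@H]2C(=O)c2ccc(OCc3ccccc3)c(OC)c2)cc1OCc1ccccc1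
F0 | step 8 | none | none
F7 | step 4 | methyl 3-[4-(benzyloxy)-3-methoxyphenyl]-3-oxopropanoate | COC(=O)CC(=O)c1ccc(OCc2ccccc2)c(OC)c1
A1 | alternative 1 | (5R)-5-{[(1R,2S,5R)-2-isopropyl-5-methylcyclohexyl]oxy}furan-2(5H)-one | O=C1C=C[C@H](O[C@@H]2C[C@H](C)CC[C@H]2C(C)C)O1
A2 | alternative 1 | 2-(benzyloxy)-4-[bis(phenylsulfanyl)methyl]-1-methoxybenzene | COc1ccc(cc1OCc1ccccc1)C(Sc1ccccc1)Sc1ccccc1
A3 | alternative 1 | 4-(benzyloxy)-3-methoxybenzyl bromide | COc1cc(CBr)ccc1OCc1ccccc1
A4 | alternative 1 | (3R,4R,5R)-3-[4-(benzyloxy)-3-methoxybenzyl]-4-{[3-(benzyloxy)-4-methoxyphenyl]bis(phenylsulfanyl)methyl}-5-{[(1R,2S,5R)-2-isopropyl-5-methylcyclohexyl]oxy}dihydrofuran-2(3H)-one | COc1ccc(cc1OCc1ccccc1)C(Sc1ccccc1)(Sc1ccccc1)[C@H]2[C@H](O[C@@H]3C[C@H](C)CC[C@H]3C(C)C)OC(=O)[C@@H]2Cc2ccc(OCc3ccccc3)c(OC)c2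
A5 | alternative 2 | (R)-2-[3-(benzyloxy)-4-methoxybenzyl]-4-[4-(benzyloxy)-3-methoxyphenyl]but-3-yn-1-ol | COc1ccc(C[C@@H](CO)C#Cc2ccc(OCc3ccccc3)c(OC)c2)cc1OCc1ccccc1
A6 | alternative 2 | (R,E)-3-[4-(benzyloxy)-3-methoxybenzylidene]-4-[3-(benzyloxy)-4-methoxybenzyl]dihydrofuran-2(3H)-one | COc1ccc(C[C@H]2COC(=O)/C2=C/c2ccc(OCc3ccccc3)c(OC)c2)cc1OCc1ccccc1
A7 | alternative 3 | methyl (E)-3-[4-(benzyloxy)-3-methoxyphenyl]prop-2-enoate | COC(=O)/C=C/c1ccc(OCc2ccccc2)c(OC)c1
A8 | alternative 3 | tert-butyl{[(E)-3-[3-(benzyloxy)-4-methoxyphenyl]prop-2-en-1-yl]oxy}dimethylsilane | COc1ccc(/C=C/CO[Si](C)(C)C(C)(C)C)cc1OCc1ccccc1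
A9 | alternative 3 | methyl all-trans-2-[4-(benzyloxy)-3-methoxyphenyl]-3-[3-(benzyloxy)-4-methoxyphenyl]-4-{[(tert-butyldimethylsilyl)oxy]methyl}cyclobutane-1-carboxylate (absolute configuration as in the SMILES) | COc1ccc(cc1OCc1ccccc1)[C@@H]2[C@@H](CO[Si](C)(C)C(C)(C)C)[C@H](C(=O)OC)[C@H]2c3ccc(OCc4ccccc4)c(OC)c3
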